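## Analysis of the target

The target is a dihydroflavonol: a chroman-4-one whose benzo ring A carries a free, carbonyl-chelated hydroxyl at C5 and a prenyl ether at O7. Ring C carries a 4-hydroxy-3-methoxyphenyl group (ring B) at C2 and a secondary hydroxyl at C3. The only stereocentres are the adjacent C2 and C3, both R, which places the aryl group and the hydroxyl trans (diequatorial), the more stable relative arrangement. Ring C is fragile: a C3 enolate can expel the O1 phenoxide (retro-oxa-Michael opening to a chalcone) and so erase C2, C3–H is epimerisable, and base with air oxidises the α-ketol to the flavonol. The prenyl ether tolerates neither hydrogenolysis nor epoxidising oxidants nor strong acid, and of the four oxygen functions (O3, O5, O7, O4') only O7 may end up alkylated. The difficulty therefore lies less in the skeleton than in the absolute configuration at C2 and in the order of events around the prenyl group and the base-sensitive ketol. The strategy rests on three facts: C4 is a single carbonyl carbon between C4a of ring A and C3, C3–C2–ring B is the two-carbon unit of an aryl acetylene, and O1 sits ortho to C4a. Ring C can therefore be assembled from an ortho-iodophenol, carbon monoxide and an alkyne, and the stereocentres can be introduced afterwards on the flat C2=C3 bond.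

## Retrosynthetic reasoning

**Target 18 back to silyl ether 17 (O4'–Si).** The last bond cut is the silicon–oxygen bond at O4'. Keeping this phenol silylated to the end means that the only acidic, unchelated phenol present during prenylation is the one at C7. The forward step is a buffered fluoride desilylation that must leave the allylic ether and the ketol alone.

**17 back to triol 15 and prenyl bromide 16 (O7–CH2).** The prenyl ether is cut next. It comes this late because its trisubstituted alkene would not survive the hydrogenolysis, the hydrogenation or the enol ether oxidation used earlier. Forward, alkylation must select O7 over O5 and O3. It should, because O7–H is para to the C4 carbonyl and by far the most acidic, O5–H is held in a hydrogen bond to C4=O, and O3–H is an alcohol.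

**15 back to dibenzyl ether 14 (two benzyl–oxygen bonds).** Ring A has to be fully etherified while C3 is enolised and while the annulation runs in hot amine. Benzyl ethers survive all of that and leave together in one hydrogenolysis. The forward step must spare the benzylic C2–O1 bond of ring C and the aryl silyl ether.

**14 back to enol silane 12 and flavanone 11 (C3–O).** The C3–O bond is cut to the silyl enol ether 12 of the (2S)-flavanone 11. The gain is that C3 is derived from C2: an oxidant approaching the C3=C4 bond anti to the C2 aryl group gives the trans ketol, which is also the more stable diastereomer. The forward sequence must form 12 without allowing a free enolate to open ring C.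

**11 back to flavone 9 (C2–H and C3–H).** Removing the two hydrogens gives flavone 9, which is flat, robust and achiral. The whole carbon skeleton can then be built without stereochemical concern, and the absolute configuration is set by a catalyst in one hydrogenation. Forward, hydrogen must reach C2 from one face; any over-reduced alcohol 10 is returned to 11 by oxidation.

**9 back to iodophenol 5, carbon monoxide 6 and alkyne 3 (C4a–C4, C4–C3, O1–C2).** This is the key disconnection. Cutting on both sides of the carbonyl carbon and at the ring oxygen reduces ring C to three pieces. The cut is made here because the carbonyl carbon is a single atom with no substituent of its own, so it can be supplied as 6, and because the remaining pieces are a symmetrically protected phloroglucinol and a vanillin-derived alkyne, each one or two steps from commercial material. The forward reaction must make carbon monoxide insertion faster than direct aryl–alkyne coupling and must close the ring in the 6-endo sense; a secondary amine directs the latter.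

**5 back to phenol 4 (C–iodine).** The carbon–iodine bond is cut to 3,5-bis(benzyloxy)phenol 4. Forward, electrophilic iodination must take place ortho to the free hydroxyl and not between the two benzyloxy groups.

**3 back to aldehyde 2 and vanillin 1 (terminal alkyne carbon, O–Si).** The terminal carbon of the alkyne is removed to give aldehyde 2, and the silyl group is removed to give vanillin 1. Forward, the one-carbon homologation must be run without methanolic base, which would threaten the aryl silyl ether para to the formyl group.

## Alternatives that were turned down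

**Alternative 1:** Ring A is cut at C8–C8a and C4a–C5 and is built last by a Diels–Alder benzannulation on a ring C building block that already holds both stereocentres.
- Forward key step: 1-methoxy-1,3-bis(trimethylsilyloxy)buta-1,3-diene A3 would add across the C4a=C8a bond of (2R,3R)-3-(tert-butyldimethylsilyloxy)-2-[4-(tert-butyldimethylsilyloxy)-3-methoxyphenyl]-5-(phenylsulfinyl)-2,3-dihydro-4H-pyran-4-one A2. The methylene terminus of the diene bonds to C8a and its ketene acetal carbon to C4a. Syn-elimination of the sulfinyl group, loss of the methoxy group and desilylation would aromatise ring A to the 5,7-diol A1.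
- For: the 5,7-diol appears unprotected, so O7 could be prenylated directly. No benzyl ethers, no hydrogenation and no enol ether oxidation are needed on the flavonoid, and both stereocentres are fixed early. On these points it is stronger than the chosen route.
- Against: the burden moves into A2. It needs its own asymmetric synthesis of a trans-2-aryl-3-silyloxy dihydropyranone, then sulfenylation and oxidation at the vinylic carbon. It already contains the epimerisable α-oxy ketone, which must survive the heating needed for cycloaddition onto a trisubstituted, donor-substituted (vinylogous ester) dienophile.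
- Comparison: the chosen route makes ring C from three pieces that are each one or two steps from commerce. In place of early stereocentres it offers that no stereocentre has to be carried through any carbon–carbon bond formation.

**Alternative 2:** C3–C4 and O1–C2 are cut. Ring A and C4 come from the ortho-quinone methide 3,5-bis(benzyloxy)-6-methylidenecyclohexa-2,4-dien-1-one A7, released by base from the sulfone 3,5-bis(benzyloxy)-2-[(4-methylphenyl)sulfonylmethyl]phenol A5. C2 and C3 come from benzyloxyacetaldehyde A6.
- Forward key step: the enamine of A6 with a diarylprolinol silyl ether catalyst would add to the exocyclic methylene carbon of A7 (the future C4), setting C3. The phenol then closes on the aldehyde to give the lactol (3S)-3,5,7-tris(benzyloxy)chroman-2-ol A4.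
- For: it is metal-free and cheap, and the oxygenated C3 centre is set directly under catalyst control. On that point it is stronger than the chosen route, which derives C3 from C2.
- Against: A4 lacks the two defining features of the target. C4 is a methylene group and C2 bears no aryl group. Aryl addition to the open aldehyde, ring closure with control of C2 by the substrate alone, and a two-stage benzylic oxidation of C4 on an electron-rich flavan would all be needed. Only then could three benzyl ethers be removed and O7 prenylated, at least six operations after the key step.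
- Comparison: this is the natural route to flavan-3-ols, not to 4-ketones. The chosen route brings C4 in at the carbonyl oxidation level from 6 and has ring B attached from the start.

**Alternative 3:** C2–C3 is cut. Ring C is closed by a carbene at C3 inserting into a benzylic C–H bond of the O1–CH2–aryl ether.
- Forward key step: the diazoketone 2-diazo-1-[2-{[3-methoxy-4-(triisopropylsilyloxy)phenyl]methoxy}-6-(tert-butyldimethylsilyloxy)-4-(prenyloxy)phenyl]ethan-1-one A9, with a chiral dirhodium tetracarboxylate (divalent rhodium), would give the (2S)-flavanone A8, forming C2–C3 and setting C2.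
- For: C2 is set in the ring-forming step and the prenyl group is in place from the start, so there is no hydrogenolysis and no late selective alkylation. On step count it is at least equal and probably shorter.
- Against: a carbene from a terminal diazoketone is the least discriminating type. The wanted path is a 1,6-insertion to a six-membered ring, while the ether oxygen O1 is placed to form a five-membered oxonium ylide whose Stevens shift would give a 2-benzylbenzofuranone. The prenyl alkene invites cyclopropanation and the electron-rich ring B invites aromatic cycloaddition. A8 still lacks O3, its enol ether would have to be oxidised in the presence of the trisubstituted alkene, and two different silyl groups remain to be removed.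
- Comparison: the chosen route accepts two more steps for the late prenylation. In return its ring closure has a mode enforced by the amine, and its stereocentre comes from a hydrogenation class already shown on flavones.

Key step: step 4

Remark: 3,5-bis(benzyloxy)phenol 4 is taken as a purchasable compound, which keeps the unselective partial benzylation of phloroglucinol out of the route.

## Route

Step 1
Reactants: 1 vanillin (4-hydroxy-3-methoxybenzaldehyde)
Product: 2 3-methoxy-4-(triisopropylsilyloxy)benzaldehyde
Conditions: TIPSCl, imidazole, DMF, rt
Reagents that add atoms: triisopropylsilyl chloride, CC(C)[Si](Cl)(C(C)C)C(C)C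
Why: Silylation of a phenol with a trialkylsilyl chloride and imidazole; the bulky triisopropylsilyl ether is chosen because it has to survive a lithium amide, hot diethylamine, hydrogenation and carbonate, and still fall to fluoride at the end.

Step 2
Reactants: 2 3-methoxy-4-(triisopropylsilyloxy)benzaldehyde
Product: 3 4-ethynyl-2-methoxy-1-(triisopropylsilyloxy)benzene
Conditions: Me3SiCHN2, LiN(iPr)2, THF, −78 °C; then 2, −78 °C → rt; H2O
Reagents that add atoms: trimethylsilyldiazomethane, C[Si](C)(C)C=[N+]=[N-]
Why: Colvin-type one-carbon homologation: lithiated trimethylsilyldiazomethane adds to the aldehyde, Peterson-type loss of silanolate gives the diazoalkene, and loss of dinitrogen with a 1,2-hydrogen shift in the alkylidene carbene gives the terminal alkyne. No methanolic base is present, so the aryl silyl ether para to the formyl group is not at risk.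

Step 3
Reactants: 4 3,5-bis(benzyloxy)phenol
Product: 5 3,5-bis(benzyloxy)-2-iodophenol
Conditions: N-iodosuccinimide (1.0 equiv), CH2Cl2, −40 → 0 °C, dark
Reagents that add atoms: N-iodosuccinimide, O=C1CCC(=O)N1I
Why: Electrophilic aromatic iodination of a strongly activated phenol; the two equivalent positions ortho to the hydroxyl are favoured statistically and sterically over C4, which lies between two benzyloxy groups. One equivalent of reagent at low temperature should limit di-iodination.

Step 4
Reactants: 5 3,5-bis(benzyloxy)-2-iodophenol, 6 carbon monoxide, 3 4-ethynyl-2-methoxy-1-(triisopropylsilyloxy)benzene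
Product: 9 5,7-bis(benzyloxy)-2-[3-methoxy-4-(triisopropylsilyloxy)phenyl]-4H-chromen-4-one, via hydroxyaryl ynone 7 (not isolated), via enaminone 8 (not isolated)
Conditions: PdCl2(PPh3)2 (5 mol %), CO (20 bar), Et2NH, 120 °C
Reagents that add atoms: none
Why: PdCl2(PPh3)2 is reduced in situ to zerovalent palladium, which adds oxidatively to the carbon–iodine bond of 5; carbon monoxide 6 inserts to give the aroyl complex of divalent palladium, and amine-assisted coupling with alkyne 3 followed by reductive elimination forms C4a–C4 and C4–C3 and releases ynone 7. Diethylamine then adds to the triple bond of 7 to give enaminone 8, and the ortho phenol attacks the amine-bearing carbon (the future C2) with loss of the amine, forming O1–C2. Ring C thus closes in the 6-endo mode, formally a 6-endo-trig addition–elimination on 8. The closest known reaction type is the palladium-catalysed carbonylative annulation of 2-iodophenols with terminal aryl acetylenes to flavones in a secondary amine. No stereocentre is created. Two selectivities are needed: carbonylative over direct coupling, which would end in a 2-arylbenzofuran, and 6-endo over 5-exo closure, which would give the aurone. The first is secured by the carbon monoxide pressure, the absence of copper and the two ortho oxygen substituents flanking the palladium-bearing carbon, which favour insertion of the small carbon monoxide over transmetalation; the second is secured by the enaminone, whose only electrophilic carbon is the one that leads to the six-membered ring.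

Step 5
Reactants: 9 5,7-bis(benzyloxy)-2-[3-methoxy-4-(triisopropylsilyloxy)phenyl]-4H-chromen-4-one
Product: 11 (2S)-5,7-bis(benzyloxy)-2-[3-methoxy-4-(triisopropylsilyloxy)phenyl]chroman-4-one, via cis-flavan-4-ol 10 (not isolated)
Conditions: [Ru(cod)(2-methylallyl)2] (5 mol %), SINpEt·HBF4 (1,3-bis[1-(1-naphthyl)ethyl]imidazolinium tetrafluoroborate, antipode giving 2S, 10 mol %), KOtBu (15 mol %), H2 (100 bar), toluene, rt; then Dess–Martin periodinane, pyridine, CH2Cl2, 0 °C → rt
Reagents that add atoms: none
Why: Ruthenium–N-heterocyclic carbene catalysed asymmetric hydrogenation of a flavone: the chiral carbene ligand differentiates the faces of the C2=C3 bond and so sets C2, and the ligand antipode is chosen (and confirmed on the first run) to give 2S. The catalyst is expected to reduce part of the ketone to the cis alcohol 10 as well, and Dess–Martin oxidation of the crude mixture should return it to 11 without touching C2. Benzyl and silyl ethers are inert to the homogeneous catalyst.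

Step 6
Reactants: 11 (2S)-5,7-bis(benzyloxy)-2-[3-methoxy-4-(triisopropylsilyloxy)phenyl]chroman-4-one
Product: 12 (2S)-5,7-bis(benzyloxy)-2-[3-methoxy-4-(triisopropylsilyloxy)phenyl]-4-(trimethylsilyloxy)-2H-chromene
Conditions: Me3SiCl, then LiN(SiMe3)2, THF, −78 °C; pentane, filtration, used crude
Reagents that add atoms: chlorotrimethylsilane, C[Si](C)(C)Cl
Why: Silyl enol ether formation by kinetic deprotonation at C3 under internal-quench conditions: the silyl chloride is present before the amide is added, so the enolate should be trapped at −78 °C faster than it can expel the O1 phenoxide, and C2 keeps its configuration.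

Step 7
Reactants: 12 (2S)-5,7-bis(benzyloxy)-2-[3-methoxy-4-(triisopropylsilyloxy)phenyl]-4-(trimethylsilyloxy)-2H-chromene
Product: 14 (2R,3R)-5,7-bis(benzyloxy)-3-hydroxy-2-[3-methoxy-4-(triisopropylsilyloxy)phenyl]chroman-4-one, via silyloxy epoxide 13 (not isolated)
Conditions: dimethyldioxirane, acetone–CH2Cl2, −40 °C; then aq. citric acid, THF, 0 °C
Reagents that add atoms: dimethyldioxirane, CC1(C)OO1
Why: Rubottom oxidation: the dioxirane epoxidises the electron-rich enol ether on the face anti to the C2 aryl group to give 13, and mild acid opens the silyloxy epoxide to the α-hydroxy ketone, so C3–O ends up trans to the aryl group (3R). The trans ketol is also the more stable diastereomer, which backs up the kinetic preference. The C2 descriptor changes from S to R only because O3 raises the priority of C3.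

Step 8
Reactants: 14 (2R,3R)-5,7-bis(benzyloxy)-3-hydroxy-2-[3-methoxy-4-(triisopropylsilyloxy)phenyl]chroman-4-one
Product: 15 (2R,3R)-3,5,7-trihydroxy-2-[3-methoxy-4-(triisopropylsilyloxy)phenyl]chroman-4-one
Conditions: H2 (1 atm), Pd/C (10 %), EtOAc–THF, rt
Reagents that add atoms: none
Why: Hydrogenolysis of aryl benzyl ethers over palladium on carbon; at one atmosphere in a non-acidic solvent the benzylic C2–O1 bond of ring C, the hydrogen-bonded ketone and the aryl silyl ether should stay intact.

Step 9
Reactants: 15 (2R,3R)-3,5,7-trihydroxy-2-[3-methoxy-4-(triisopropylsilyloxy)phenyl]chroman-4-one, 16 prenyl bromide (1-bromo-3-methylbut-2-ene)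
Product: 17 (2R,3R)-3,5-dihydroxy-2-[3-methoxy-4-(triisopropylsilyloxy)phenyl]-7-[(3-methylbut-2-en-1-yl)oxy]chroman-4-one
Conditions: K2CO3 (1.2 equiv), acetone, rt, argon
Reagents that add atoms: none
Why: Williamson ether synthesis: one equivalent of weak base deprotonates only the 7-hydroxyl (para to C4=O), which attacks the primary allylic bromide in an SN2 reaction. The chelated 5-OH, the 3-OH and the silylated O4' should not react, and acetone at room temperature under argon should keep ring C closed and unoxidised.

Step 10
Reactants: 17 (2R,3R)-3,5-dihydroxy-2-[3-methoxy-4-(triisopropylsilyloxy)phenyl]-7-[(3-methylbut-2-en-1-yl)oxy]chroman-4-one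
Product: 18 (2R,3R)-3,5-dihydroxy-2-(4-hydroxy-3-methoxyphenyl)-7-[(3-methylbut-2-en-1-yl)oxy]chroman-4-one
Conditions: Bu4NF, AcOH (1:1), THF, 0 °C
Reagents that add atoms: none
Why: Fluoride cleavage of the aryl silyl ether; acetic acid protonates the liberated phenoxide at once, so the base-sensitive ketol and the prenyl ether should be untouched.

## Compound list

1 | vanillin (4-hydroxy-3-methoxybenzaldehyde) | COc1cc(C=O)ccc1O | starting material
2 | 3-methoxy-4-(triisopropylsilyloxy)benzaldehyde | COc1cc(C=O)ccc1O[Si](C(C)C)(C(C)C)C(C)C | intermediate
3 | 4-ethynyl-2-methoxy-1-(triisopropylsilyloxy)benzene | C#Cc1ccc(O[Si](C(C)C)(C(C)C)C(C)C)c(OC)c1 | intermediate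
4 | 3,5-bis(benzyloxy)phenol | Oc1cc(OCc2ccccc2)cc(OCc2ccccc2)c1 | starting material
5 | 3,5-bis(benzyloxy)-2-iodophenol | Oc1cc(OCc2ccccc2)cc(OCc2ccccc2)c1I | intermediate
6 | carbon monoxide | [C-]#[O+] | starting material
7 | 1-[2,4-bis(benzyloxy)-6-hydroxyphenyl]-3-[3-methoxy-4-(triisopropylsilyloxy)phenyl]prop-2-yn-1-one | COc1cc(C#CC(=O)c2c(O)cc(OCc3ccccc3)cc2OCc2ccccc2)ccc1O[Si](C(C)C)(C(C)C)C(C)C | intermediate
8 | 1-[2,4-bis(benzyloxy)-6-hydroxyphenyl]-3-(diethylamino)-3-[3-methoxy-4-(triisopropylsilyloxy)phenyl]prop-2-en-1-one (double-bond geometry not defined) | CCN(CC)C(=CC(=O)c1c(O)cc(OCc2ccccc2)cc1OCc1ccccc1)c1ccc(O[Si](C(C)C)(C(C)C)C(C)C)c(OC)c1 | intermediate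
9 | 5,7-bis(benzyloxy)-2-[3-methoxy-4-(triisopropylsilyloxy)phenyl]-4H-chromen-4-one | COc1cc(-c2cc(=O)c3c(OCc4ccccc4)cc(OCc4ccccc4)cc3o2)ccc1O[Si](C(C)C)(C(C)C)C(C)C | intermediate
10 | (2S,4S)-5,7-bis(benzyloxy)-2-[3-methoxy-4-(triisopropylsilyloxy)phenyl]chroman-4-ol (2,4-cis) | COc1cc([C@H]2Oc3cc(OCc4ccccc4)cc(OCc4ccccc4)c3[C@@H](O)C2)ccc1O[Si](C(C)C)(C(C)C)C(C)C | intermediate
11 | (2S)-5,7-bis(benzyloxy)-2-[3-methoxy-4-(triisopropylsilyloxy)phenyl]chroman-4-one | COc1cc([C@H]2Oc3cc(OCc4ccccc4)cc(OCc4ccccc4)c3C(=O)C2)ccc1O[Si](C(C)C)(C(C)C)C(C)C | intermediate
12 | (2S)-5,7-bis(benzyloxy)-2-[3-methoxy-4-(triisopropylsilyloxy)phenyl]-4-(trimethylsilyloxy)-2H-chromene | COc1cc([C@H]2Oc3cc(OCc4ccccc4)cc(OCc4ccccc4)c3C(O[Si](C)(C)C)=C2)ccc1O[Si](C(C)C)(C(C)C)C(C)C | intermediate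
13 | (2R,3R,4R)-5,7-bis(benzyloxy)-3,4-epoxy-2-[3-methoxy-4-(triisopropylsilyloxy)phenyl]-4-(trimethylsilyloxy)chromane (epoxide oxygen anti to the C2 aryl group) | COc1cc([C@H]2Oc3cc(OCc4ccccc4)cc(OCc4ccccc4)c3[C@]5(O[Si](C)(C)C)O[C@H]25)ccc1O[Si](C(C)C)(C(C)C)C(C)C | intermediate
14 | (2R,3R)-5,7-bis(benzyloxy)-3-hydroxy-2-[3-methoxy-4-(triisopropylsilyloxy)phenyl]chroman-4-one | COc1cc([C@H]2Oc3cc(OCc4ccccc4)cc(OCc4ccccc4)c3C(=O)[C@@H]2O)ccc1O[Si](C(C)C)(C(C)C)C(C)C | intermediate
15 | (2R,3R)-3,5,7-trihydroxy-2-[3-methoxy-4-(triisopropylsilyloxy)phenyl]chroman-4-one | COc1cc([C@H]2Oc3cc(O)cc(O)c3C(=O)[C@@H]2O)ccc1O[Si](C(C)C)(C(C)C)C(C)C | intermediate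
16 | prenyl bromide (1-bromo-3-methylbut-2-ene) | CC(C)=CCBr | starting material
17 | (2R,3R)-3,5-dihydroxy-2-[3-methoxy-4-(triisopropylsilyloxy)phenyl]-7-[(3-methylbut-2-en-1-yl)oxy]chroman-4-one | COc1cc([C@H]2Oc3cc(OCC=C(C)C)cc(O)c3C(=O)[C@@H]2O)ccc1O[Si](C(C)C)(C(C)C)C(C)C | intermediate
18 | (2R,3R)-3,5-dihydroxy-2-(4-hydroxy-3-methoxyphenyl)-7-[(3-methylbut-2-en-1-yl)oxy]chroman-4-one | COc1cc([C@H]2Oc3cc(OCC=C(C)C)cc(O)c3C(=O)[C@@H]2O)ccc1O | target

## Step count and least certain steps

Total: 10 steps. Longest linear sequence: 9 steps (vanillin 1 through steps 1, 2 and 4 to 10); the ring A branch contributes step 3.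

**Step 4 (key step).** The most likely failures are:
- direct aryl–alkyne coupling without carbon monoxide insertion, followed by cyclisation to a benzofuran;
- capture of the aroyl–palladium intermediate by diethylamine to give the amide;
- slow oxidative addition, because the carbon–iodine bond is electron-rich and flanked by two oxygen substituents;
- partial loss of the silyl group in hot amine.

Fallback: the C4 carbon is carried by the alkyne partner instead of by carbon monoxide. It sets out from 5 and 3 and rejoins the route at 9.
- 5 is protected with chloromethyl methyl ether and iPr2NEt as 1,5-bis(benzyloxy)-2-iodo-3-(methoxymethoxy)benzene F1.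
- 3 is deprotonated with n-BuLi and acylated with N-methoxy-N-methylcarbamoyl chloride to N-methoxy-N-methyl-3-[3-methoxy-4-(triisopropylsilyloxy)phenyl]prop-2-ynamide F2.
- Iodine–magnesium exchange on F1 with iPrMgCl·LiCl and addition to F2 gives 1-[2,4-bis(benzyloxy)-6-(methoxymethoxy)phenyl]-3-[3-methoxy-4-(triisopropylsilyloxy)phenyl]prop-2-yn-1-one F3.
- Mild aqueous acid removes the acetal ortho to the ketone to give 7, now isolated.
- Diethylamine in ethanol closes 7 by way of 8 to 9.

**Step 5.** Face discrimination may be poor or conversion incomplete on a 5,7-dioxygenated flavone with a bulky para-silyloxyphenyl group at C2, since the substrate is more electron-rich and more hindered than simple flavones. The electron-rich flavan-4-ol may also ionise at C4 during re-oxidation.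

Fallback: a racemic reduction followed by kinetic resolution. It sets out from 9 and rejoins at 11.
- Conjugate reduction of 9 with an achiral copper hydride (Cu(OAc)2, 1,2-bis(diphenylphosphino)benzene, (EtO)2MeSiH, t-BuOH, toluene) gives rac-5,7-bis(benzyloxy)-2-[3-methoxy-4-(triisopropylsilyloxy)phenyl]chroman-4-one F4.
- Asymmetric transfer hydrogenation with RuCl(p-cymene)(TsDPEN) of the appropriate antipode in HCO2H–Et3N reduces the (2R) enantiomer to (2R,4R)-5,7-bis(benzyloxy)-2-[3-methoxy-4-(triisopropylsilyloxy)phenyl]chroman-4-ol F5 and leaves (2S)-11. This caps the material throughput at half.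

**Step 6 (together with step 7).** Opening of ring C by β-elimination of the O1 phenoxide from the C3 enolate would erode the configuration at C2. In step 7, incomplete facial selectivity of the epoxidation or oxidation of the electron-rich rings would lower the yield of the trans ketol.

Fallback: a sequence that never forms an enolate. It sets out from 11 and rejoins at 14.
- NaBH4 reduces 11 to the cis alcohol 10.
- Dehydration with methyl N-(triethylammoniosulfonyl)carbamate gives (2S)-5,7-bis(benzyloxy)-2-[3-methoxy-4-(triisopropylsilyloxy)phenyl]-2H-chromene F6.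
- OsO4 (catalytic) with N-methylmorpholine N-oxide dihydroxylates the C3=C4 bond anti to the aryl group to give (2R,3S,4S)-5,7-bis(benzyloxy)-2-[3-methoxy-4-(triisopropylsilyloxy)phenyl]chroman-3,4-diol F7.
- DDQ oxidises only the benzylic C4 alcohol, which is activated by the ortho and para alkoxy groups of ring A, to give 14.

**Step 9.** Base may open ring C or epimerise it, air may oxidise the ketol to the flavonol, and over-alkylation at O5 or carbon alkylation at C6 or C8 may occur, because the phloroglucinol-type ring is an ambident nucleophile once deprotonated.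

Fallback: alkylation without base. It sets out from 15 and rejoins at 17. A Mitsunobu etherification with 3-methylbut-2-en-1-ol, PPh3 and diisopropyl azodicarboxylate in THF at 0 °C engages only the most acidic phenol, O7–H. No new intermediate is formed.

**Step 3.** Iodination may go para to the hydroxyl (between the two benzyloxy groups) or go twice, because all three free ring positions are activated by all three oxygens.

Fallback: directed metalation, which cannot reach the para position. It sets out from 4 and rejoins at 5.
- 4 is acylated with diethylcarbamoyl chloride and K2CO3 to 3,5-bis(benzyloxy)phenyl N,N-diethylcarbamate F8.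
- Ortho-lithiation with s-BuLi and TMEDA in THF at −78 °C, kept short to avoid benzylic metalation, and quenching with iodine gives 3,5-bis(benzyloxy)-2-iodophenyl N,N-diethylcarbamate F9.
- NaOH in ethanol at reflux cleaves the carbamate to 5.

## Further compounds

F1 | step 4 | 1,5-bis(benzyloxy)-2-iodo-3-(methoxymethoxy)benzene | COCOc1cc(OCc2ccccc2)cc(OCc2ccccc2)c1I
F2 | step 4 | N-methoxy-N-methyl-3-[3-methoxy-4-(triisopropylsilyloxy)phenyl]prop-2-ynamide | CON(C)C(=O)C#Cc1ccc(O[Si](C(C)C)(C(C)C)C(C)C)c(OC)c1
F3 | step 4 | 1-[2,4-bis(benzyloxy)-6-(methoxymethoxy)phenyl]-3-[3-methoxy-4-(triisopropylsilyloxy)phenyl]prop-2-yn-1-one | COCOc1cc(OCc2ccccc2)cc(OCc2ccccc2)c1C(=O)C#Cc1ccc(O[Si](C(C)C)(C(C)C)C(C)C)c(OC)c1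
F4 | step 5 | rac-5,7-bis(benzyloxy)-2-[3-methoxy-4-(triisopropylsilyloxy)phenyl]chroman-4-one | COc1cc(C2Oc3cc(OCc4ccccc4)cc(OCc4ccccc4)c3C(=O)C2)ccc1O[Si](C(C)C)(C(C)C)C(C)C
F5 | step 5 | (2R,4R)-5,7-bis(benzyloxy)-2-[3-methoxy-4-(triisopropylsilyloxy)phenyl]chroman-4-ol | COc1cc([C@@H]2Oc3cc(OCc4ccccc4)cc(OCc4ccccc4)c3[C@H](O)C2)ccc1O[Si](C(C)C)(C(C)C)C(C)C
F6 | step 6 | (2S)-5,7-bis(benzyloxy)-2-[3-methoxy-4-(triisopropylsilyloxy)phenyl]-2H-chromene | COc1cc([C@H]2Oc3cc(OCc4ccccc4)cc(OCc4ccccc4)c3C=C2)ccc1O[Si](C(C)C)(C(C)C)C(C)C
F7 | step 6 | (2R,3S,4S)-5,7-bis(benzyloxy)-2-[3-methoxy-4-(triisopropylsilyloxy)phenyl]chroman-3,4-diol | COc1cc([C@H]2Oc3cc(OCc4ccccc4)cc(OCc4ccccc4)c3[C@H](O)[C@@H]2O)ccc1O[Si](C(C)C)(C(C)C)C(C)C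
F0 | step 9 | none | none
F8 | step 3 | 3,5-bis(benzyloxy)phenyl N,N-diethylcarbamate | CCN(CC)C(=O)Oc1cc(OCc2ccccc2)cc(OCc2ccccc2)c1
F9 | step 3 | 3,5-bis(benzyloxy)-2-iodophenyl N,N-diethylcarbamate | CCN(CC)C(=O)Oc1cc(OCc2ccccc2)cc(OCc2ccccc2)c1I
A1 | alternative 1 | (2R,3R)-3-(tert-butyldimethylsilyloxy)-2-[4-(tert-butyldimethylsilyloxy)-3-methoxyphenyl]-5,7-dihydroxychroman-4-one | COc1cc([C@H]2Oc3cc(O)cc(O)c3C(=O)[C@@H]2O[Si](C)(C)C(C)(C)C)ccc1O[Si](C)(C)C(C)(C)C
A2 | alternative 1 | (2R,3R)-3-(tert-butyldimethylsilyloxy)-2-[4-(tert-butyldimethylsilyloxy)-3-methoxyphenyl]-5-(phenylsulfinyl)-2,3-dihydro-4H-pyran-4-one (sulfur configuration not defined) | COc1cc([C@H]2OC=C(S(=O)c3ccccc3)C(=O)[C@@H]2O[Si](C)(C)C(C)(C)C)ccc1O[Si](C)(C)C(C)(C)C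
A3 | alternative 1 | 1-methoxy-1,3-bis(trimethylsilyloxy)buta-1,3-diene | C=C(O[Si](C)(C)C)C=C(OC)O[Si](C)(C)C
A4 | alternative 2 | (3S)-3,5,7-tris(benzyloxy)chroman-2-ol (anomeric mixture) | OC1Oc2cc(OCc3ccccc3)cc(OCc3ccccc3)c2C[C@@H]1OCc1ccccc1
A5 | alternative 2 | 3,5-bis(benzyloxy)-2-[(4-methylphenyl)sulfonylmethyl]phenol | Cc1ccc(S(=O)(=O)Cc2c(O)cc(OCc3ccccc3)cc2OCc2ccccc2)cc1
A6 | alternative 2 | benzyloxyacetaldehyde | O=CCOCc1ccccc1
A7 | alternative 2 | 3,5-bis(benzyloxy)-6-methylidenecyclohexa-2,4-dien-1-one | C=C1C(=O)C=C(OCc2ccccc2)C=C1OCc1ccccc1
A8 | alternative 3 | (2S)-5-(tert-butyldimethylsilyloxy)-2-[3-methoxy-4-(triisopropylsilyloxy)phenyl]-7-(prenyloxy)chroman-4-one | COc1cc([C@H]2Oc3cc(OCC=C(C)C)cc(O[Si](C)(C)C(C)(C)C)c3C(=O)C2)ccc1O[Si](C(C)C)(C(C)C)C(C)C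
A9 | alternative 3 | 2-diazo-1-[2-{[3-methoxy-4-(triisopropylsilyloxy)phenyl]methoxy}-6-(tert-butyldimethylsilyloxy)-4-(prenyloxy)phenyl]ethan-1-one | COc1cc(COc2cc(OCC=C(C)C)cc(O[Si](C)(C)C(C)(C)C)c2C(=O)C=[N+]=[N-])ccc1O[Si](C(C)C)(C(C)C)C(C)C
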